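The route rests on disconnecting the aryl–oxygen bond O1–C7a of the dihydrofuran ring. Because C3 lies α to C2, the precursor is a racemic C2 ketone whose C3 carries a 2-fluoro-3-methoxyphenyl group (ring A). Rapid base-mediated racemisation at C3 lets one dynamic kinetic asymmetric hydrogenation set C2 and C3 together. The resulting alkoxide O1, placed for five-membered closure onto the fluorine-bearing C7a, then closes the furan ring by intramolecular SNAr in the same flask. The ketone comes from a palladium-catalysed α-arylation of protected propiosyringone. The C5 propenyl group is attached last by sterically controlled C–H borylation and Suzuki coupling, C5–H being the only unhindered aryl C–H.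

Key step: step 3

Remark: atoms are numbered as in 2,3-dihydro-1-benzofuran (O1, C2, C3, C3a, C4 to C7, C7a; ring A is the benzo ring, ring B the syringyl ring), and the (S)/(S) catalyst of step 3 is assumed to give the (R)-carbinol as it does with simple aryl alkyl ketones; if the sense proves opposite, its enantiomer is used.

Step 1
Reactants: 1 1-(4-hydroxy-3,5-dimethoxyphenyl)propan-1-one (propiosyringone)
Product: 2 1-[3,5-dimethoxy-4-(methoxymethoxy)phenyl]propan-1-one
Conditions: NaH (1.2 equiv), MOMCl (1.2 equiv), DMF, 0 °C to rt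
Reagents that add atoms: chloromethyl methyl ether (MOMCl), COCCl
Why: Williamson-type O-alkylation of the phenoxide should give the MOM ether, a base-stable mask for the phenol through the three basic steps that follow.

Step 2
Reactants: 2 1-[3,5-dimethoxy-4-(methoxymethoxy)phenyl]propan-1-one; 3 1-bromo-2-fluoro-3-methoxybenzene
Product: 4 rac-2-(2-fluoro-3-methoxyphenyl)-1-[3,5-dimethoxy-4-(methoxymethoxy)phenyl]propan-1-one
Conditions: Pd2(dba)3 (1 mol %), P(tBu)3·HBF4 (2.4 mol %), NaOtBu (2.2 equiv), toluene, 70 °C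
Reagents that add atoms: none
Why: Palladium-catalysed ketone α-arylation (Buchwald–Hartwig type) should proceed by oxidative addition of zerovalent palladium into the C–Br bond (C–F stays inert), enolate binding and reductive elimination, and the new C3 centre is formed racemic on purpose because step 3 resolves it dynamically.

Step 3
Reactants: 4 rac-2-(2-fluoro-3-methoxyphenyl)-1-[3,5-dimethoxy-4-(methoxymethoxy)phenyl]propan-1-one
Product: 6 (2R,3R)-2-[3,5-dimethoxy-4-(methoxymethoxy)phenyl]-7-methoxy-3-methyl-2,3-dihydro-1-benzofuran, via (1R,2R)-fluoro alcohol 5 (not isolated)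
Conditions: H2 (10 atm), RuCl2[(S)-xylbinap][(S)-daipen] (1 mol %), KOtBu (0.5 equiv), iPrOH, 25 °C; then evaporate, KOtBu (2.0 equiv), DMSO, 70 °C
Reagents that add atoms: none
Why: Under KOtBu the C3–H, flanked by ring A and the C2 carbonyl, exchanges rapidly, so both enantiomers of 4 interconvert while the hydride formed from RuCl2[(S)-xylbinap][(S)-daipen] delivers hydride and proton to the carbonyl in an outer-sphere step (Noyori asymmetric hydrogenation with dynamic kinetic resolution). The catalyst pocket selects the carbonyl face that gives the (R)-carbinol at C2, and only the C3-(R) enantiomer presents that face with ring A anti to the incoming hydride (Felkin–Anh), so C3 is set by matched substrate control and 5 should form as the (1R,2R) isomer. After solvent exchange the potassium alkoxide O1 adds to the fluorine-bearing C7a to give a Meisenheimer anion that expels fluoride, the closest known reaction being the base-mediated intramolecular SNAr of 2-(2-fluoroaryl)ethanols to 2,3-dihydrobenzofurans. The furan ring closes in a 5-exo-trig mode, the negative charge being taken up by the ring A π system outside the new ring. No bond to C2 or C3 is broken in the closure, so the (1R,2R) alcohol maps onto the trans-(2R,3R) ring. The step needs racemisation faster than reduction, secured by the acidic C3–H, and clean ipso attack, secured by the 1,5 relation of O1 to C7a and by the absence of a hydrogen ortho to fluorine, which excludes an aryne path.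

Step 4
Reactants: 6 (2R,3R)-2-[3,5-dimethoxy-4-(methoxymethoxy)phenyl]-7-methoxy-3-methyl-2,3-dihydro-1-benzofuran; 7 (E)-1-bromoprop-1-ene
Product: 9 (2R,3R)-2-[3,5-dimethoxy-4-(methoxymethoxy)phenyl]-7-methoxy-3-methyl-5-[(E)-prop-1-en-1-yl]-2,3-dihydro-1-benzofuran, via C5 pinacol boronate 8 (not isolated)
Conditions: [Ir(OMe)(cod)]2 (1.5 mol %), 4,4′-di-tert-butyl-2,2′-bipyridine (3 mol %), B2pin2 (1.0 equiv), THF, 80 °C; then Pd(dppf)Cl2 (5 mol %), K3PO4 (aq, 3 equiv), 7 (3 equiv), 60 °C
Reagents that add atoms: bis(pinacolato)diboron, CC1(C)OB(OC1(C)C)B1OC(C)(C)C(C)(C)O1 (supplies the boryl group of 8; no atom of it stays in 9)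
Why: Iridium-catalysed C–H borylation is governed by sterics and should select C5–H, the only aryl C–H without an ortho substituent (C4 adjoins C3a, C6 adjoins the C7 methoxy group, both ring B hydrogens are flanked twice), and the Suzuki–Miyaura coupling that follows transfers the propenyl group with retention of the E geometry.

Step 5
Reactants: 9 (2R,3R)-2-[3,5-dimethoxy-4-(methoxymethoxy)phenyl]-7-methoxy-3-methyl-5-[(E)-prop-1-en-1-yl]-2,3-dihydro-1-benzofuran
Product: 10 2,6-dimethoxy-4-[(2R,3R)-7-methoxy-3-methyl-5-[(E)-prop-1-en-1-yl]-2,3-dihydro-1-benzofuran-2-yl]phenol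
Conditions: HCl (0.1 M), MeOH/THF (1:1), 25 to 40 °C
Reagents that add atoms: none
Why: Acid-catalysed acetal exchange of the aryl MOM ether with methanol should release the phenol and dimethoxymethane without touching C2, C3 or the (E)-alkene, any reversible ionisation at C2 re-closing to the more stable trans ring.

Compound list
1 | 1-(4-hydroxy-3,5-dimethoxyphenyl)propan-1-one (propiosyringone) | CCC(=O)c1cc(OC)c(O)c(OC)c1 | starting material
2 | 1-[3,5-dimethoxy-4-(methoxymethoxy)phenyl]propan-1-one | CCC(=O)c1cc(OC)c(OCOC)c(OC)c1 | intermediate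
3 | 1-bromo-2-fluoro-3-methoxybenzene | COc1cccc(Br)c1F | starting material
4 | rac-2-(2-fluoro-3-methoxyphenyl)-1-[3,5-dimethoxy-4-(methoxymethoxy)phenyl]propan-1-one | CC(C(=O)c1cc(OC)c(OCOC)c(OC)c1)c1cccc(OC)c1F | intermediate
5 | (1R,2R)-2-(2-fluoro-3-methoxyphenyl)-1-[3,5-dimethoxy-4-(methoxymethoxy)phenyl]propan-1-ol | C[C@H](c1cccc(OC)c1F)[C@@H](O)c1cc(OC)c(OCOC)c(OC)c1 | intermediate
6 | (2R,3R)-2-[3,5-dimethoxy-4-(methoxymethoxy)phenyl]-7-methoxy-3-methyl-2,3-dihydro-1-benzofuran | c1cc(OC)c2c(c1)[C@@H](C)[C@H](c1cc(OC)c(OCOC)c(OC)c1)O2 | intermediate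
7 | (E)-1-bromoprop-1-ene | C/C=C/Br | starting material
8 | 2-[(2R,3R)-2-[3,5-dimethoxy-4-(methoxymethoxy)phenyl]-7-methoxy-3-methyl-2,3-dihydro-1-benzofuran-5-yl]-4,4,5,5-tetramethyl-1,3,2-dioxaborolane | CC1(C)OB(OC1(C)C)c1cc(OC)c2c(c1)[C@@H](C)[C@H](c1cc(OC)c(OCOC)c(OC)c1)O2 | intermediate
9 | (2R,3R)-2-[3,5-dimethoxy-4-(methoxymethoxy)phenyl]-7-methoxy-3-methyl-5-[(E)-prop-1-en-1-yl]-2,3-dihydro-1-benzofuran | C/C=C/c1cc(OC)c2c(c1)[C@@H](C)[C@H](c1cc(OC)c(OCOC)c(OC)c1)O2 | intermediate
10 | 2,6-dimethoxy-4-[(2R,3R)-7-methoxy-3-methyl-5-[(E)-prop-1-en-1-yl]-2,3-dihydro-1-benzofuran-2-yl]phenol | C/C=C/c1cc(OC)c2c(c1)[C@@H](C)[C@H](c1cc(OC)c(O)c(OC)c1)O2 | target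

Total step count: 5. Longest linear sequence: 5 steps (1 → 2 → 4 → 6 → 9 → 10); compounds 3 and 7 are bought.

Steps most likely to fail

Step 3. The alkoxide may add too slowly to the unactivated, methoxy-flanked fluoroarene, so that prolonged heating in KOtBu/DMSO degrades the material before the ring closes. The fallback sets out from 2 and replaces the SNAr by a palladium-catalysed C–O coupling. α-Arylation of 2 under the step 2 conditions with commercial 1-bromo-2-chloro-3-methoxybenzene (C–Br selective) should give rac-2-(2-chloro-3-methoxyphenyl)-1-[3,5-dimethoxy-4-(methoxymethoxy)phenyl]propan-1-one F1. The same dynamic kinetic hydrogenation should give the isolated (1R,2R)-2-(2-chloro-3-methoxyphenyl)-1-[3,5-dimethoxy-4-(methoxymethoxy)phenyl]propan-1-ol F2. Intramolecular Buchwald etherification (Pd(OAc)2, 2-(di-tert-butylphosphino)-1,1′-binaphthyl, Cs2CO3, toluene, 80 °C) should then close the same O1–C7a bond by oxidative addition, alkoxide exchange and reductive elimination, coming back to the route at 6.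

Step 4. The borylation may lose site selectivity or stall on the ether-rich late intermediate, or the boronate may protodeboronate before it couples. The fallback sets out from 3 and installs the C5 handle on the simple arene, where C5–H is again the only unhindered C–H. Borylation with [Ir(OMe)(cod)]2/4,4′-di-tert-butyl-2,2′-bipyridine/B2pin2 should give 2-(3-bromo-4-fluoro-5-methoxyphenyl)-4,4,5,5-tetramethyl-1,3,2-dioxaborolane F3, which is chlorinated in the same flask with CuCl2 in MeOH/H2O to 1-bromo-5-chloro-2-fluoro-3-methoxybenzene F4. α-Arylation of 2 with F4 under the step 2 conditions should give rac-2-(5-chloro-2-fluoro-3-methoxyphenyl)-1-[3,5-dimethoxy-4-(methoxymethoxy)phenyl]propan-1-one F5. The step 3 conditions should lead, through (1R,2R)-2-(5-chloro-2-fluoro-3-methoxyphenyl)-1-[3,5-dimethoxy-4-(methoxymethoxy)phenyl]propan-1-ol F6, to (2R,3R)-5-chloro-2-[3,5-dimethoxy-4-(methoxymethoxy)phenyl]-7-methoxy-3-methyl-2,3-dihydro-1-benzofuran F7. Suzuki coupling of F7 with potassium (E)-prop-1-enyltrifluoroborate (Pd(OAc)2, SPhos, K2CO3, toluene/H2O, 85 °C) comes back to the route at 9.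

Step 5. Protic acid may ionise the C2–O1 benzylic ether or protonate the electron-rich propenyl group (ring opening, solvent addition, dimerisation) faster than the acetal is cleaved. The fallback sets out from 9 and avoids protic acid. Et3SiOTf with 2,2′-bipyridyl in CH2Cl2 at 0 °C should convert the aryl MOM ether directly into triethyl{2,6-dimethoxy-4-[(2R,3R)-7-methoxy-3-methyl-5-[(E)-prop-1-en-1-yl]-2,3-dihydro-1-benzofuran-2-yl]phenoxy}silane F8. Bu4NF in THF at 0 °C should then free the phenol, coming back to the route at 10.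

Further compounds
F1 | step 3 | rac-2-(2-chloro-3-methoxyphenyl)-1-[3,5-dimethoxy-4-(methoxymethoxy)phenyl]propan-1-one | CC(C(=O)c1cc(OC)c(OCOC)c(OC)c1)c1cccc(OC)c1Cl
F2 | step 3 | (1R,2R)-2-(2-chloro-3-methoxyphenyl)-1-[3,5-dimethoxy-4-(methoxymethoxy)phenyl]propan-1-ol | C[C@H](c1cccc(OC)c1Cl)[C@@H](O)c1cc(OC)c(OCOC)c(OC)c1
F3 | step 4 | 2-(3-bromo-4-fluoro-5-methoxyphenyl)-4,4,5,5-tetramethyl-1,3,2-dioxaborolane | COc1cc(cc(Br)c1F)B1OC(C)(C)C(C)(C)O1
F4 | step 4 | 1-bromo-5-chloro-2-fluoro-3-methoxybenzene | COc1cc(Cl)cc(Br)c1F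
F5 | step 4 | rac-2-(5-chloro-2-fluoro-3-methoxyphenyl)-1-[3,5-dimethoxy-4-(methoxymethoxy)phenyl]propan-1-one | CC(C(=O)c1cc(OC)c(OCOC)c(OC)c1)c1cc(Cl)cc(OC)c1F
F6 | step 4 | (1R,2R)-2-(5-chloro-2-fluoro-3-methoxyphenyl)-1-[3,5-dimethoxy-4-(methoxymethoxy)phenyl]propan-1-ol | C[C@H](c1cc(Cl)cc(OC)c1F)[C@@H](O)c1cc(OC)c(OCOC)c(OC)c1
F7 | step 4 | (2R,3R)-5-chloro-2-[3,5-dimethoxy-4-(methoxymethoxy)phenyl]-7-methoxy-3-methyl-2,3-dihydro-1-benzofuran | Clc1cc(OC)c2c(c1)[C@@H](C)[C@H](c1cc(OC)c(OCOC)c(OC)c1)O2
F8 | step 5 | triethyl{2,6-dimethoxy-4-[(2R,3R)-7-methoxy-3-methyl-5-[(E)-prop-1-en-1-yl]-2,3-dihydro-1-benzofuran-2-yl]phenoxy}silane | C/C=C/c1cc(OC)c2c(c1)[C@@H](C)[C@H](c1cc(OC)c(O[Si](CC)(CC)CC)c(OC)c1)O2
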